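**Retrosynthetic overview**
1. The last bond made is the ring B C3–OH (last stereocentre): photosensitised singlet-oxygen oxygenation of the silyl dienol ether of the fully assembled ester. The ester C–O bond is cut to a hydroxy dienone core and a (2E,4E)-dienoic acid.
2. Core dienone ⇐ enone (quinone dehydrogenation) ⇐ pinane-fused tricyclic enone, whose gem-dimethyl bridge carbon is excised as acetone and replaced by OH with retention (C–C to C–O).
3. Tricyclic enone ⇐ Robinson annulation on 3-methyl-cis-verbanone ⇐ (−)-verbenone; the cyclobutane controls both methyl centres and carries the future C6 oxygen position.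
4. Dienoic acid ⇐ Heck coupling of (E)-3-iodoacrylic acid with (S)-3-methylpent-1-en-3-ol ⇐ (S)-linalool by dealkenylative chain shortening.
5. Ring order: ring A is bought (the six-membered ring of verbenone), ring B is annulated onto it, and the four-membered ring is opened afterwards.

Assumption: both terpene starting materials are bought in high enantiomeric purity (≥97% ee); metal enolates and catalyst-bound species are treated as transient and are not numbered.

**Step 1**
Reactants: 1 (1S,5S)-(−)-verbenone [(1S,5S)-4,6,6-trimethylbicyclo[3.1.1]hept-3-en-2-one]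
Product: 2 (1S,4R,5S)-4,6,6-trimethylbicyclo[3.1.1]heptan-2-one (cis-verbanone; C4 methyl syn to the gem-dimethyl bridge)
Conditions: H2 (1 atm), 10% Pd/C, EtOAc, 23 °C
Reagents that add atoms: none
Why: Heterogeneous catalytic hydrogenation delivers H2 to the enone C=C from the face opposite the gem-dimethyl bridge, so the C4 methyl ends up syn to that bridge (4R).

**Step 2**
Reactants: 2 (1S,4R,5S)-4,6,6-trimethylbicyclo[3.1.1]heptan-2-one
Product: 3 (1S,3R,4S,5S)-3,4,6,6-tetramethylbicyclo[3.1.1]heptan-2-one (C3 methyl anti to the bridge; trans to the C4 methyl)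
Conditions: LiN(iPr)2, THF, −78 °C; MeI, −78 → 0 °C
Reagents that add atoms: iodomethane CI
Why: Kinetic enolate alkylation is regiospecific because the other α-carbon is a bridgehead that cannot enolise, and MeI enters anti to the gem-dimethyl bridge (this centre is flattened again in step 3).

**Step 3**
Reactants: 3 (1S,3R,4S,5S)-3,4,6,6-tetramethylbicyclo[3.1.1]heptan-2-one; 4 3-(trimethylsilyl)but-3-en-2-one
Product: 7 (4aR,5S,6S,8S)-4a,5,9,9-tetramethyl-4,4a,5,6,7,8-hexahydro-6,8-methanonaphthalen-2(3H)-one (pinane-fused tricyclic enone), via silyl diketone 5 (not isolated), via diketone 6 (not isolated)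
Conditions: LiN(iPr)2, THF, −78 → 0 °C; 4, −78 → −20 °C; then KOH, MeOH, 65 °C
Reagents that add atoms: none
Why: Robinson annulation in its Stork α-silyl vinyl ketone form: the only possible enolate adds to 4 (Michael addition) from the open face anti to the gem-dimethyl bridge, which pushes the C3 methyl syn to the bridge and cis to the C4 methyl (quaternary centre 4aR set by the bought bridge), and KOH/MeOH then removes silicon and closes ring B by aldol condensation.

**Step 4**
Reactants: 7 (4aR,5S,6S,8S)-4a,5,9,9-tetramethyl-4,4a,5,6,7,8-hexahydro-6,8-methanonaphthalen-2(3H)-one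
Product: 9 (4aR,5R,6S)-6-hydroxy-4a,5-dimethyl-4,4a,5,6,7,8-hexahydronaphthalen-2(3H)-one, via hydroperoxide 8 (not isolated)
Conditions: H2O2·urea (3 equiv), TfOH (20 mol %), (CF3)2CHOH/CH2Cl2, 0 → 23 °C; aq Na2SO3 work-up
Reagents that add atoms: hydrogen peroxide OO
Why: Proposed new method: protonation of the enone carbonyl of 7 should trigger the vinylogous cyclobutylcarbinyl-cation fragmentation of the C8–C9 bond (the path by which HCl opens pinane-fused enones) to a dienol that tautomerises back to the enone and a tertiary carbocation on the former bridge carbon, hydrogen peroxide traps that cation as tertiary hydroperoxide 8, and the same acid then promotes a Hock (Criegee-type) 1,2-shift of the secondary ring carbon C6 from carbon to oxygen with retention followed by hydrolysis of the oxocarbenium ion to acetone and 9, so the bridge carbon is exchanged for a hydroxyl on the face it occupied (6S, cis to both methyls); the closest known reactions are the acid cleavage of the pinane cyclobutane in annulated nopinone enones and the cumene-type Hock rearrangement of tertiary hydroperoxides, which have not been run as one cascade on such a substrate.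

**Step 5**
Reactants: 9 (4aR,5R,6S)-6-hydroxy-4a,5-dimethyl-4,4a,5,6,7,8-hexahydronaphthalen-2(3H)-one
Product: 10 (4aR,5R,6S)-6-hydroxy-4a,5-dimethyl-4,4a,5,6-tetrahydronaphthalen-2(3H)-one
Conditions: chloranil (1.3 equiv), tBuOH, 82 °C
Reagents that add atoms: none
Why: Quinone dehydrogenation through the heteroannular dienol (hydride abstraction from C7 by chloranil) gives the linear dienone regioselectively, the classic chloranil γ,δ-dehydrogenation of enones, and touches no stereocentre.

**Step 6**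
Reactants: 11 (S)-(+)-linalool [(3S)-3,7-dimethylocta-1,6-dien-3-ol]
Product: 13 (3S)-3-methylpent-1-en-3-ol, via methoxy hydroperoxide 12 (not isolated)
Conditions: O3 (1.0 equiv), MeOH, −78 °C; then FeSO4·7H2O (1.2 equiv), PhSH (1.5 equiv), 0 → 23 °C
Reagents that add atoms: none
Why: Dealkenylative hydrogenation: ozone cleaves only the electron-rich trisubstituted alkene to the α-methoxy hydroperoxide, divalent iron reduces it to an alkoxy radical that loses methyl formate by β-scission, and the primary radical takes H from PhSH, so the homoprenyl arm is cut back to ethyl while the bought carbinol stereocentre is untouched.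

**Step 7**
Reactants: 13 (3S)-3-methylpent-1-en-3-ol; 14 (2E)-3-iodoprop-2-enoic acid
Product: 15 (2E,4E,6S)-6-hydroxy-6-methylocta-2,4-dienoic acid
Conditions: Pd(OAc)2 (5 mol %), K2CO3, Bu4NCl, DMF, 50 °C; then aq HCl to pH 3
Reagents that add atoms: none
Why: Heck reaction under Jeffery conditions: the vinyl–palladium species adds to the terminal alkene carbon and β-hydride elimination can only run away from the fully substituted carbinol carbon, giving the 2E,4E-diene with retention of the iodoacrylate geometry.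

**Step 8**
Reactants: 10 (4aR,5R,6S)-6-hydroxy-4a,5-dimethyl-4,4a,5,6-tetrahydronaphthalen-2(3H)-one; 15 (2E,4E,6S)-6-hydroxy-6-methylocta-2,4-dienoic acid
Product: 17 (4aR,5R,6S)-4a,5-dimethyl-2-oxo-2,3,4,4a,5,6-hexahydronaphthalen-6-yl (2E,4E,6S)-6-hydroxy-6-methylocta-2,4-dienoate, via mixed anhydride 16 (not isolated)
Conditions: 15, 2,4,6-Cl3C6H2COCl, Et3N, THF, 0 → 23 °C; then 10, DMAP, toluene, 40 °C
Reagents that add atoms: none
Why: Yamaguchi esterification acylates the hindered secondary allylic hydroxyl of 10 at its O–H bond (configuration at C6 retained), while the tertiary hydroxyl of 15 is too hindered to react.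

**Step 9**
Reactants: 17 (4aR,5R,6S)-4a,5-dimethyl-2-oxo-2,3,4,4a,5,6-hexahydronaphthalen-6-yl (2E,4E,6S)-6-hydroxy-6-methylocta-2,4-dienoate
Product: 21 CNP0260852.4 [(3R,4aR,5R,6S)-3-hydroxy-4a,5-dimethyl-2-oxo-2,3,4,4a,5,6-hexahydronaphthalen-6-yl (2E,4E,6S)-6-hydroxy-6-methylocta-2,4-dienoate], via silyl trienol ether 18 (not isolated), via silyl peroxide 19 (not isolated), via bis-silyl ether 20 (not isolated)
Conditions: LiN(SiMe3)2 (2.3 equiv), Me3SiCl, THF, −78 °C; O2, tetraphenylporphyrin (1 mol %), hν (white LEDs), CH2Cl2, −78 °C; PPh3, −78 → 0 °C; citric acid, MeOH, 23 °C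
Reagents that add atoms: dioxygen O=O
Why: Kinetic α′-enolisation and silylation give the cross-conjugated 2-silyloxy diene of ring B, which photosensitised singlet oxygen attacks (Schenck-type silyl-ene/[4+2] oxygenation) far faster than the electron-poor dienoate and from the face opposite the axial angular methyl, so the new C3–O bond is trans to that methyl (3R) before PPh3 reduction of the peroxide and desilylation release 21.

**Compound list**
1 | (1S,5S)-(−)-verbenone, (1S,5S)-4,6,6-trimethylbicyclo[3.1.1]hept-3-en-2-one | CC1=CC(=O)[C@H]2C[C@@H]1C2(C)C | starting material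
2 | (1S,4R,5S)-4,6,6-trimethylbicyclo[3.1.1]heptan-2-one (cis-verbanone) | C[C@@H]1CC(=O)[C@H]2C[C@@H]1C2(C)C | intermediate
3 | (1S,3R,4S,5S)-3,4,6,6-tetramethylbicyclo[3.1.1]heptan-2-one | C[C@@H]1[C@@H](C)C(=O)[C@H]2C[C@@H]1C2(C)C | intermediate
4 | 3-(trimethylsilyl)but-3-en-2-one | CC(=O)C(=C)[Si](C)(C)C | starting material
5 | (1S,3R,4S,5S)-3,4,6,6-tetramethyl-3-[3-oxo-2-(trimethylsilyl)butyl]bicyclo[3.1.1]heptan-2-one (both epimers at the silyl-bearing carbon) | C[C@@H]1[C@@](C)(CC(C(C)=O)[Si](C)(C)C)C(=O)[C@H]2C[C@@H]1C2(C)C | intermediate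
6 | (1S,3R,4S,5S)-3,4,6,6-tetramethyl-3-(3-oxobutyl)bicyclo[3.1.1]heptan-2-one | C[C@@H]1[C@@](C)(CCC(C)=O)C(=O)[C@H]2C[C@@H]1C2(C)C | intermediate
7 | (4aR,5S,6S,8S)-4a,5,9,9-tetramethyl-4,4a,5,6,7,8-hexahydro-6,8-methanonaphthalen-2(3H)-one | C[C@@H]1[C@@]2(C)CCC(=O)C=C2[C@H]3C[C@@H]1C3(C)C | intermediate
8 | (4aR,5S,6S)-6-(2-hydroperoxypropan-2-yl)-4a,5-dimethyl-4,4a,5,6,7,8-hexahydronaphthalen-2(3H)-one | CC(C)(OO)[C@H]1CCC2=CC(=O)CC[C@]2(C)[C@H]1C | intermediate
9 | (4aR,5R,6S)-6-hydroxy-4a,5-dimethyl-4,4a,5,6,7,8-hexahydronaphthalen-2(3H)-one | O[C@H]1CCC2=CC(=O)CC[C@]2(C)[C@H]1C | intermediate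
10 | (4aR,5R,6S)-6-hydroxy-4a,5-dimethyl-4,4a,5,6-tetrahydronaphthalen-2(3H)-one | O[C@H]1C=CC2=CC(=O)CC[C@]2(C)[C@H]1C | intermediate
11 | (S)-(+)-linalool, (3S)-3,7-dimethylocta-1,6-dien-3-ol | CC(C)=CCC[C@](C)(O)C=C | starting material
12 | (3S)-6-hydroperoxy-6-methoxy-3-methylhex-1-en-3-ol (both epimers at C6) | COC(OO)CC[C@](C)(O)C=C | intermediate
13 | (3S)-3-methylpent-1-en-3-ol | CC[C@](C)(O)C=C | intermediate
14 | (2E)-3-iodoprop-2-enoic acid | OC(=O)/C=C/I | starting material
15 | (2E,4E,6S)-6-hydroxy-6-methylocta-2,4-dienoic acid | CC[C@](C)(O)/C=C/C=C/C(O)=O | intermediate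
16 | (2E,4E,6S)-6-hydroxy-6-methylocta-2,4-dienoic 2,4,6-trichlorobenzoic anhydride | CC[C@](C)(O)/C=C/C=C/C(=O)OC(=O)c1c(Cl)cc(Cl)cc1Cl | intermediate
17 | (4aR,5R,6S)-4a,5-dimethyl-2-oxo-2,3,4,4a,5,6-hexahydronaphthalen-6-yl (2E,4E,6S)-6-hydroxy-6-methylocta-2,4-dienoate | CC[C@](C)(O)/C=C/C=C/C(=O)O[C@H]1C=CC2=CC(=O)CC[C@]2(C)[C@H]1C | intermediate
18 | (4aR,5R,6S)-4a,5-dimethyl-2-(trimethylsilyloxy)-4,4a,5,6-tetrahydronaphthalen-6-yl (2E,4E,6S)-6-methyl-6-(trimethylsilyloxy)octa-2,4-dienoate | CC[C@](C)(O[Si](C)(C)C)/C=C/C=C/C(=O)O[C@H]1C=CC2=CC(O[Si](C)(C)C)=CC[C@]2(C)[C@H]1C | intermediate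
19 | (3R,4aR,5R,6S)-4a,5-dimethyl-2-oxo-3-(trimethylsilylperoxy)-2,3,4,4a,5,6-hexahydronaphthalen-6-yl (2E,4E,6S)-6-methyl-6-(trimethylsilyloxy)octa-2,4-dienoate | CC[C@](C)(O[Si](C)(C)C)/C=C/C=C/C(=O)O[C@H]1C=CC2=CC(=O)[C@H](OO[Si](C)(C)C)C[C@]2(C)[C@H]1C | intermediate
20 | (3R,4aR,5R,6S)-4a,5-dimethyl-2-oxo-3-(trimethylsilyloxy)-2,3,4,4a,5,6-hexahydronaphthalen-6-yl (2E,4E,6S)-6-methyl-6-(trimethylsilyloxy)octa-2,4-dienoate | CC[C@](C)(O[Si](C)(C)C)/C=C/C=C/C(=O)O[C@H]1C=CC2=CC(=O)[C@H](O[Si](C)(C)C)C[C@]2(C)[C@H]1C | intermediate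
21 | CNP0260852.4, (3R,4aR,5R,6S)-3-hydroxy-4a,5-dimethyl-2-oxo-2,3,4,4a,5,6-hexahydronaphthalen-6-yl (2E,4E,6S)-6-hydroxy-6-methylocta-2,4-dienoate | CC[C@](C)(O)/C=C/C=C/C(=O)O[C@H]1C=CC2=CC(=O)[C@H](O)C[C@]2(C)[C@H]1C | target

**Step count and risks**
Total steps: 9. Longest linear sequence: 7 (steps 1, 2, 3, 4, 5, 8, 9); steps 6 and 7 make the side chain.

Most likely to fail:

- **Step 4 (the new cascade).** Risks are Baeyer–Villiger or other over-oxidation by acidic peroxide, and methyl instead of ring-carbon migration in the Hock step. The fallback uses known chemistry, sets out from 7 and comes back at 9. HCl in AcOH opens the cyclobutane to tertiary chloride F1; NaOAc in AcOH at 100 °C eliminates HCl to give isopropenyl enone F2; ozonolysis in CH2Cl2/MeOH at −78 °C followed by Ac2O, Et3N and DMAP (Criegee rearrangement, retention) gives acetate F3; K2CO3 in MeOH then gives 9. This costs three extra steps.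

- **Step 6.** Risks are thiyl-radical addition to the vinyl group and over-ozonolysis. The fallback sets out from 11 and comes back at 15. Heck coupling of 11 with 14 (Pd(OAc)2, K2CO3, Bu4NCl, DMF) is run first and gives trienoic acid F4; ozonolysis of its trisubstituted alkene (1 equiv O3, CH2Cl2/MeOH, −78 °C; Me2S) gives oxo acid F5 (in equilibrium with its lactol); Tsuji–Wilkinson decarbonylation with RhCl(PPh3)3 in toluene at 110 °C removes the aldehyde carbon and delivers 15.

- **Step 9.** Risks are the regiochemistry of enolisation on the polyfunctional ester and the handling of the peroxide. The fallback sets out from 17 and comes back at 21. Radical α′-acetoxylation of the dienone with Mn(OAc)3 in benzene at 80 °C gives acetoxy ketone F6 (acetate trans to the angular methyl after equilibration); selective methanolysis of the α-keto acetate (K2CO3, MeOH, 0 °C) then gives 21.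

**Further compounds**
F1 | step 4 | (4aR,5S,6S)-6-(2-chloropropan-2-yl)-4a,5-dimethyl-4,4a,5,6,7,8-hexahydronaphthalen-2(3H)-one | CC(C)(Cl)[C@H]1CCC2=CC(=O)CC[C@]2(C)[C@H]1C
F2 | step 4 | (4aR,5S,6S)-4a,5-dimethyl-6-(prop-1-en-2-yl)-4,4a,5,6,7,8-hexahydronaphthalen-2(3H)-one | CC(=C)[C@H]1CCC2=CC(=O)CC[C@]2(C)[C@H]1C
F3 | step 4 | (4aR,5R,6S)-6-acetoxy-4a,5-dimethyl-4,4a,5,6,7,8-hexahydronaphthalen-2(3H)-one | CC(=O)O[C@H]1CCC2=CC(=O)CC[C@]2(C)[C@H]1C
F4 | step 6 | (2E,4E,6S)-6-hydroxy-6,10-dimethylundeca-2,4,9-trienoic acid | CC(C)=CCC[C@](C)(O)/C=C/C=C/C(=O)O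
F5 | step 6 | (2E,4E,6S)-6-hydroxy-6-methyl-9-oxonona-2,4-dienoic acid | O=CCC[C@](C)(O)/C=C/C=C/C(=O)O
F6 | step 9 | (3R,4aR,5R,6S)-3-acetoxy-4a,5-dimethyl-2-oxo-2,3,4,4a,5,6-hexahydronaphthalen-6-yl (2E,4E,6S)-6-hydroxy-6-methylocta-2,4-dienoate | CC[C@](C)(O)/C=C/C=C/C(=O)O[C@H]1C=CC2=CC(=O)[C@H](OC(C)=O)C[C@]2(C)[C@H]1C
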